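**Retrosynthetic overview**
1. Target ⇒ 11,14-quinone (C12–OH put in last by epoxidation/isomerisation) ⇒ 11,14-dimethoxyarene (oxidative demethylation); 7α-OAc ⇒ C7 aryl ketone (reagent-controlled reduction).
2. Ring B ⇒ intramolecular Friedel–Crafts acylation (C7–C8) of a ring A/arene acid.
3. C10–C20 bond and the 19,10-lactone ⇒ benzylic organometal from 2,5-dimethoxy-p-cymene + C10 ketone; the axial alkoxide closes onto the C19 ester.
4. Ring A (C4 quaternary, C5) ⇒ amine-catalysed double Michael (formal [4+2]) of a vinyl ketone with methyl (Z)-2-methyl-3-nitroacrylate, then denitration.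
5. Ring order: A, then lactone, then B; ring C is bought as the arene and oxidised at the end.

Assumption: atom labels C1–C20 follow icetexane numbering (C19 = lactone carbonyl, C20 = benzylic CH2); the catalyst in step 3 is used as the pseudo-enantiomer that delivers the drawn configuration; arene 12 and acid 6 are bought.

**Step 1**
Reactants: 1 methyl pyruvate; 2 nitromethane
Product: 5 methyl (2Z)-2-methyl-3-nitroprop-2-enoate, via nitro-aldol adduct 3 (not isolated), via tertiary mesylate 4 (not isolated)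
Conditions: MeNO2 (5 equiv), Et3N (10 mol %), 0 °C → rt; evaporate; MsCl, Et3N, CH2Cl2, −20 → 0 °C
Reagents that add atoms: none
Why: Henry (nitro-aldol) addition to the activated ketone, then mesylation/E1cB dehydration, is the usual entry to 2-alkyl-3-nitroacrylates and is expected to give mainly the Z isomer (nitro trans to methyl, cis to ester), purified by chromatography; no stereocentre is carried on.

**Step 2**
Reactants: 6 4-tert-butoxy-4-oxobutanoic acid
Product: 8 tert-butyl 4-oxohex-5-enoate, via acid chloride 7 (not isolated)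
Conditions: (COCl)2, DMF (cat.), CH2Cl2, 0 °C; evaporate; tributyl(vinyl)stannane, PdCl2(PPh3)2 (2 mol %), toluene, 60 °C; KF work-up, store cold over BHT
Reagents that add atoms: tributyl(vinyl)stannane, C=C[Sn](CCCC)(CCCC)CCCC
Why: Stille acyl chloride–vinylstannane ketone synthesis gives the vinyl ketone without over-addition, and the tert-butyl ester survives brief cold acid chloride formation.

**Step 3**
Reactants: 8 tert-butyl 4-oxohex-5-enoate; 5 methyl (2Z)-2-methyl-3-nitroprop-2-enoate
Product: 10 methyl (1R,2S,6S)-2-(2-tert-butoxy-2-oxoethyl)-1-methyl-6-nitro-3-oxocyclohexane-1-carboxylate, via open-chain Michael adduct 9 (not isolated)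
Conditions: 9-amino-9-deoxy-epi-quinidine or 9-amino-9-deoxy-epi-quinine (20 mol %, pseudo-enantiomer as required for 10), 2-fluorobenzoic acid (40 mol %), toluene, 25 °C, 8 (1.5 equiv) added slowly
Reagents that add atoms: none
Why: Proposed new method: the cinchona primary amine turns 8 into a 2-amino-1,3-diene whose α′-carbon (C5) attacks the carbon β to nitro of 5 (C4, creating the Me/CO2Me quaternary centre) in a synclinal, hydrogen-bond-organised transition state (protonated quinuclidine holds the nitro group, the catalyst shields one diene face and so sets absolute configuration), and the nitronate then closes ring A by intramolecular Michael addition onto the vinyl iminium; because CO2Me is cis to NO2 in the Z acceptor, the endo mode puts the CH2CO2t-Bu arm cis to CO2Me (the all-cis chair with axial ester, C3 nitro configuration irrelevant); the closest known chemistry is the primary-amine-catalysed enone/nitroalkene double Michael (formal [4+2]) to 4-nitrocyclohexanones, not yet shown with a vinyl ketone or with a 2-alkyl-3-nitroacrylate that builds an ester-bearing quaternary ring carbon.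

**Step 4**
Reactants: 10 methyl (1R,2S,6S)-2-(2-tert-butoxy-2-oxoethyl)-1-methyl-6-nitro-3-oxocyclohexane-1-carboxylate
Product: 11 methyl (1S,2S)-2-(2-tert-butoxy-2-oxoethyl)-1-methyl-3-oxocyclohexane-1-carboxylate
Conditions: Bu3SnH (5 equiv), azobisisobutyronitrile (0.5 equiv), toluene, 110 °C
Reagents that add atoms: none
Why: Radical denitration (Ono–Tanner) replaces the secondary nitro group by hydrogen, and at high stannane concentration hydrogen transfer outruns any 1,2-ester shift; C4 and C5 are untouched (the descriptor at C4 changes only through CIP priorities).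

**Step 5**
Reactants: 11 methyl (1S,2S)-2-(2-tert-butoxy-2-oxoethyl)-1-methyl-3-oxocyclohexane-1-carboxylate; 12 1,4-dimethoxy-2-methyl-5-(propan-2-yl)benzene
Product: 15 tert-butyl 2-[(1S,5S,8S)-5-{[2,5-dimethoxy-4-(propan-2-yl)phenyl]methyl}-1-methyl-7-oxo-6-oxabicyclo[3.2.1]octan-8-yl]acetate, via benzylic potassium reagent 13 (not isolated), via tertiary alkoxide 14 (not isolated)
Conditions: 12 (1.5 equiv), n-BuLi, KOt-Bu, 2,2,6,6-tetramethylpiperidine, THF, −78 °C; cannulate into 11 + LaCl3·2LiCl, THF, −78 °C → rt; aq. NH4Cl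
Reagents that add atoms: none
Why: Mixed Li/K amide metalation is selective for the benzylic methyl, and the lanthanum-moderated benzyl nucleophile adds 1,2 to the ketone from the equatorial direction because the axial C4 ester blocks the axial path, so the new C10 alkoxide is axial and 1,3-diaxial to that ester and expels methoxide to form the bridged lactone (C10 set; the tert-butyl ester is too hindered to compete).

**Step 6**
Reactants: 15 tert-butyl 2-[(1S,5S,8S)-5-{[2,5-dimethoxy-4-(propan-2-yl)phenyl]methyl}-1-methyl-7-oxo-6-oxabicyclo[3.2.1]octan-8-yl]acetate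
Product: 18 (4S,5S,10S)-11,14-dimethoxy-7-oxoicetexa-8,11,13-trien-19,10-olide, via free carboxylic acid 16 (not isolated), via mixed trifluoroacetic anhydride 17 (not isolated)
Conditions: CF3CO2H, CH2Cl2, rt; evaporate; (CF3CO)2O, CH2Cl2, 0 °C → rt (TfOH, 5 mol %, if slow)
Reagents that add atoms: none
Why: Acidolysis of the tert-butyl ester and mixed-anhydride Friedel–Crafts acylation at the only reachable ring position (C8, ortho to OMe) closes seven-membered ring B; the lactone and all stereocentres are inert.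

**Step 7**
Reactants: 18 (4S,5S,10S)-11,14-dimethoxy-7-oxoicetexa-8,11,13-trien-19,10-olide
Product: 20 (4S,5S,7R,10S)-7-acetoxy-11,14-dimethoxyicetexa-8,11,13-trien-19,10-olide, via benzylic alcohol 19 (not isolated)
Conditions: (S)-2-methyl-CBS-oxazaborolidine [(3aS)-1-methyl-3,3-diphenyltetrahydro-1H,3H-pyrrolo[1,2-c][1,3,2]oxazaborole] (0.3 equiv), BH3·SMe2, THF, −20 °C; MeOH; evaporate; Ac2O, DMAP, pyridine, rt
Reagents that add atoms: acetic anhydride, CC(=O)OC(C)=O
Why: Corey–Bakshi–Shibata reduction with the aryl group as the large substituent gives the (7R) = 7α alcohol under catalyst control, and it is acetylated in the same flask; borane does not touch the lactone.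

**Step 8**
Reactants: 20 (4S,5S,7R,10S)-7-acetoxy-11,14-dimethoxyicetexa-8,11,13-trien-19,10-olide
Product: 21 (4S,5S,7R,10S)-7-acetoxy-11,14-dioxoicetexa-8,12-dien-19,10-olide
Conditions: (NH4)2Ce(NO3)6 (2.5 equiv), MeCN/H2O, 0 °C, 15 min
Reagents that add atoms: water, O
Why: Oxidative demethylation of the 1,4-dimethoxyarene gives the para-quinone; the acetate and lactone survive the short, cold, acidic oxidation and no stereocentre is involved.

**Step 9**
Reactants: 21 (4S,5S,7R,10S)-7-acetoxy-11,14-dioxoicetexa-8,12-dien-19,10-olide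
Product: 23 7α-acetoxy-6,7-dihydroicetexone [(4S,5S,7R,10S)-7-acetoxy-12-hydroxy-11,14-dioxoicetexa-8,12-dien-19,10-olide], via epoxyquinone 22 (not isolated)
Conditions: 30 % H2O2, Na2CO3, THF/H2O, 0 °C, 15 min; extract; H2SO4 on SiO2, CH2Cl2, 0 °C
Reagents that add atoms: hydrogen peroxide, OO
Why: Weitz–Scheffer epoxidation hits the only enedione C=C that carries hydrogen (C12=C13; C8=C9 is tetrasubstituted), and acid-promoted epoxide opening/enolisation gives the 2-hydroxy-1,4-quinone with OH at C12; weak base, short contact and low temperature keep the C7 acetate, and no stereocentre is touched.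

**Compound list**
1 | methyl pyruvate (methyl 2-oxopropanoate) | CC(=O)C(=O)OC | starting material
2 | nitromethane | C[N+](=O)[O-] | starting material
3 | methyl 2-hydroxy-2-methyl-3-nitropropanoate (racemic) | COC(=O)C(C)(O)C[N+](=O)[O-] | intermediate
4 | methyl 2-methyl-2-(methylsulfonyloxy)-3-nitropropanoate (racemic) | COC(=O)C(C)(OS(C)(=O)=O)C[N+](=O)[O-] | intermediate
5 | methyl (2Z)-2-methyl-3-nitroprop-2-enoate | COC(=O)/C(C)=C\[N+](=O)[O-] | intermediate
6 | 4-tert-butoxy-4-oxobutanoic acid (mono-tert-butyl succinate) | CC(C)(C)OC(=O)CCC(=O)O | starting material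
7 | tert-butyl 4-chloro-4-oxobutanoate | CC(C)(C)OC(=O)CCC(Cl)=O | intermediate
8 | tert-butyl 4-oxohex-5-enoate | C=CC(=O)CCC(=O)OC(C)(C)C | intermediate
9 | 5-tert-butyl 1-methyl (2R,3S)-2-methyl-2-(nitromethyl)-3-(prop-2-enoyl)pentanedioate | C=CC(=O)[C@@H](CC(=O)OC(C)(C)C)[C@](C)(C[N+](=O)[O-])C(=O)OC | intermediate
10 | methyl (1R,2S,6S)-2-(2-tert-butoxy-2-oxoethyl)-1-methyl-6-nitro-3-oxocyclohexane-1-carboxylate | CC(C)(C)OC(=O)C[C@@H]1C(=O)CC[C@H]([N+](=O)[O-])[C@]1(C)C(=O)OC | intermediate
11 | methyl (1S,2S)-2-(2-tert-butoxy-2-oxoethyl)-1-methyl-3-oxocyclohexane-1-carboxylate | CC(C)(C)OC(=O)C[C@@H]1C(=O)CCC[C@]1(C)C(=O)OC | intermediate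
12 | 1,4-dimethoxy-2-methyl-5-(propan-2-yl)benzene (2,5-dimethoxy-p-cymene) | Cc1cc(OC)c(C(C)C)cc1OC | starting material
13 | {[2,5-dimethoxy-4-(propan-2-yl)phenyl]methyl}potassium | [K]Cc1cc(OC)c(C(C)C)cc1OC | intermediate
14 | methyl (1S,2S,3S)-2-(2-tert-butoxy-2-oxoethyl)-3-{[2,5-dimethoxy-4-(propan-2-yl)phenyl]methyl}-3-hydroxy-1-methylcyclohexane-1-carboxylate (as its metal alkoxide) | CC(C)(C)OC(=O)C[C@@H]1[C@](O)(CCC[C@]1(C)C(=O)OC)Cc1cc(OC)c(C(C)C)cc1OC | intermediate
15 | tert-butyl 2-[(1S,5S,8S)-5-{[2,5-dimethoxy-4-(propan-2-yl)phenyl]methyl}-1-methyl-7-oxo-6-oxabicyclo[3.2.1]octan-8-yl]acetate | CC(C)(C)OC(=O)C[C@@H]1[C@]2(CCC[C@]1(C)C(=O)O2)Cc1cc(OC)c(C(C)C)cc1OC | intermediate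
16 | 2-[(1S,5S,8S)-5-{[2,5-dimethoxy-4-(propan-2-yl)phenyl]methyl}-1-methyl-7-oxo-6-oxabicyclo[3.2.1]octan-8-yl]acetic acid | OC(=O)C[C@@H]1[C@]2(CCC[C@]1(C)C(=O)O2)Cc1cc(OC)c(C(C)C)cc1OC | intermediate
17 | mixed anhydride of 16 with trifluoroacetic acid | O=C(OC(=O)C(F)(F)F)C[C@@H]1[C@]2(CCC[C@]1(C)C(=O)O2)Cc1cc(OC)c(C(C)C)cc1OC | intermediate
18 | (4S,5S,10S)-11,14-dimethoxy-7-oxoicetexa-8,11,13-trien-19,10-olide (rings A, B, C closed; aryl ketone at C7) | O=C1C[C@@H]2[C@]3(CCC[C@]2(C)C(=O)O3)Cc2c1c(OC)c(C(C)C)cc2OC | intermediate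
19 | (4S,5S,7R,10S)-7-hydroxy-11,14-dimethoxyicetexa-8,11,13-trien-19,10-olide (7α-OH) | O[C@@H]1C[C@@H]2[C@]3(CCC[C@]2(C)C(=O)O3)Cc2c1c(OC)c(C(C)C)cc2OC | intermediate
20 | (4S,5S,7R,10S)-7-acetoxy-11,14-dimethoxyicetexa-8,11,13-trien-19,10-olide | CC(=O)O[C@@H]1C[C@@H]2[C@]3(CCC[C@]2(C)C(=O)O3)Cc2c1c(OC)c(C(C)C)cc2OC | intermediate
21 | (4S,5S,7R,10S)-7-acetoxy-11,14-dioxoicetexa-8,12-dien-19,10-olide | CC(=O)O[C@@H]1C[C@@H]2[C@]3(CCC[C@]2(C)C(=O)O3)CC2=C1C(=O)C(C(C)C)=CC2=O | intermediate
22 | 12,13-epoxide of 21 (epoxide configuration not defined) | CC(=O)O[C@@H]1C[C@@H]2[C@]3(CCC[C@]2(C)C(=O)O3)CC2=C1C(=O)C1(C(C)C)OC1C2=O | intermediate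
23 | 7α-acetoxy-6,7-dihydroicetexone | CC(=O)O[C@@H]1C[C@@H]2[C@]3(CCC[C@]2(C)C(=O)O3)CC2=C1C(=O)C(C(C)C)=C(O)C2=O | target

**Totals**
Total steps: 9. Longest linear sequence: 8 (steps 2–9, or 1 and 3–9).

**Three steps most likely to fail**

Step 3 (new double Michael; risks are aza-Michael loss of catalyst to the vinyl ketone, slow attack at the fully substituted acceptor carbon, and Z/E scrambling of 5). The fallback uses known chemistry, sets out from 5 and comes back at 10. Commercial tert-butyl 4-oxobutanoate is added to 5 by established enamine catalysis (a Pro-Pro-type tripeptide or a diphenylprolinol trimethylsilyl ether with an acid co-catalyst, the reported kind of aldehyde addition to 2-substituted 3-nitroacrylates) to give the γ-nitro aldehyde 5-tert-butyl 1-methyl (2R,3S)-3-formyl-2-methyl-2-(nitromethyl)pentanedioate F1. Vinylmagnesium bromide (2.2 equiv, LaCl3·2LiCl, −78 °C; the first equivalent is spent on the nitronate) gives the allylic alcohol 5-tert-butyl 1-methyl (2R,3S)-3-(1-hydroxyprop-2-en-1-yl)-2-methyl-2-(nitromethyl)pentanedioate F2. Dess–Martin periodinane then gives enone 9, this time isolated, and catalytic DBU closes ring A by intramolecular nitro-Michael addition to 10, with C5 settling in the same all-cis chair.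

Step 5 (benzylic versus ring metalation, enolisation of the hindered ketone, face of attack). The fallback reverses the polarity at C20, sets out from 11 and comes back at 15. Corey–Chaykovsky methylenation (Me3S(O)I, NaH, DMSO; equatorial attack, axial oxygen) gives the spiro-epoxide methyl (3R,4S,5S)-4-(2-tert-butoxy-2-oxoethyl)-5-methyl-1-oxaspiro[2.5]octane-5-carboxylate F3. Commercial 1,4-dimethoxy-2-(propan-2-yl)benzene is brominated para to the isopropyl group (NBS, MeCN) to 1-bromo-2,5-dimethoxy-4-(propan-2-yl)benzene F4, which with Mg gives bromo[2,5-dimethoxy-4-(propan-2-yl)phenyl]magnesium F5. F5 opens F3 at the CH2 terminus under CuI catalysis (THF, −30 °C → rt), and the tertiary alkoxide 14 formed lactonises to 15 as in the main route.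

Step 9 (loss or elimination of the C7 acetate under the basic epoxidation or the acid isomerisation). The fallback puts the acetate on last, sets out from 19 (isolated after the reduction of step 7 instead of being acetylated) and comes back at 23. (NH4)2Ce(NO3)6 in MeCN/H2O gives (4S,5S,7R,10S)-7-hydroxy-11,14-dioxoicetexa-8,12-dien-19,10-olide F6. H2O2/Na2CO3 gives its 12,13-epoxide F7, and H2SO4 on SiO2 isomerises this to (4S,5S,7R,10S)-7,12-dihydroxy-11,14-dioxoicetexa-8,12-dien-19,10-olide F8, the free alcohol being a poor leaving group. Ac2O/pyridine/DMAP gives the 7,12-diacetate F9, and NaHCO3 in MeOH at 0 °C cleaves only the vinylogous-anhydride acetate at O12 to give 23.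

**Further compounds**
F1 | step 3 | 5-tert-butyl 1-methyl (2R,3S)-3-formyl-2-methyl-2-(nitromethyl)pentanedioate | O=C[C@@H](CC(=O)OC(C)(C)C)[C@](C)(C[N+](=O)[O-])C(=O)OC
F2 | step 3 | 5-tert-butyl 1-methyl (2R,3S)-3-(1-hydroxyprop-2-en-1-yl)-2-methyl-2-(nitromethyl)pentanedioate (carbinol epimers) | C=CC(O)[C@@H](CC(=O)OC(C)(C)C)[C@](C)(C[N+](=O)[O-])C(=O)OC
F3 | step 5 | methyl (3R,4S,5S)-4-(2-tert-butoxy-2-oxoethyl)-5-methyl-1-oxaspiro[2.5]octane-5-carboxylate | CC(C)(C)OC(=O)C[C@@H]1[C@]2(CCC[C@]1(C)C(=O)OC)CO2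
F4 | step 5 | 1-bromo-2,5-dimethoxy-4-(propan-2-yl)benzene | Brc1cc(OC)c(C(C)C)cc1OC
F5 | step 5 | bromo[2,5-dimethoxy-4-(propan-2-yl)phenyl]magnesium | Br[Mg]c1cc(OC)c(C(C)C)cc1OC
F6 | step 9 | (4S,5S,7R,10S)-7-hydroxy-11,14-dioxoicetexa-8,12-dien-19,10-olide | O[C@@H]1C[C@@H]2[C@]3(CCC[C@]2(C)C(=O)O3)CC2=C1C(=O)C(C(C)C)=CC2=O
F7 | step 9 | 12,13-epoxide of F6 (epoxide configuration not defined) | O[C@@H]1C[C@@H]2[C@]3(CCC[C@]2(C)C(=O)O3)CC2=C1C(=O)C1(C(C)C)OC1C2=O
F8 | step 9 | (4S,5S,7R,10S)-7,12-dihydroxy-11,14-dioxoicetexa-8,12-dien-19,10-olide | O[C@@H]1C[C@@H]2[C@]3(CCC[C@]2(C)C(=O)O3)CC2=C1C(=O)C(C(C)C)=C(O)C2=O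
F9 | step 9 | (4S,5S,7R,10S)-7,12-diacetoxy-11,14-dioxoicetexa-8,12-dien-19,10-olide | CC(=O)O[C@@H]1C[C@@H]2[C@]3(CCC[C@]2(C)C(=O)O3)CC2=C1C(=O)C(C(C)C)=C(OC(C)=O)C2=O
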